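## The problem

Target 18 is a (2S)-flavanone. Rings A and C form a chroman-4-one, and C2 carries a ring B that is itself the benzene ring of a 2,2-dimethyl-2H-chromene. Ring A is a phloroglucinol nucleus with free hydroxyls at C5 and C7 and a prenyl group at C8, so its three oxygens must be told apart and the prenyl group kept away from C6. Ring B carries five contiguous substituents (C1' the flavanone carbon, C2' prenyl, C3' hydroxyl, C4' pyran oxygen, C5' pyran vinyl carbon), and each must be placed without a regiochemical choice.

C2 is the only stereocentre, so nothing in the molecule can relay it and it must come from a catalyst. It is also fragile: it is benzylic to an electron-rich arene, α to O1 and β to the C4 ketone, so base opens ring C to the 2'-hydroxychalcone and strong acid ionises the C2–O1 bond, either of which racemises it. The prenyl groups ortho to phenols close to chromans with acid, and three trisubstituted olefins plus the chromene olefin rule out hydrogenolysis. Every protecting group must therefore leave near neutrality without a reductant.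

The enabling feature is that C2 bears both O1 and ring B, whose pyran oxygen is para to C1'. As the CH2 of a benzyl ether on O1, its C–H bonds are doubly activated toward an electrophilic metal carbene. C3, α to the C4 carbonyl, is the natural carbon of a diazoketone, and C3, C4, C4a, C8a, O1 and C2 are exactly the six atoms of ring C.

## Retrosynthesis

**18 ⇒ 17.** The three O–Si bonds at O5, O7 and O3' are cut. Triisopropylsilyl ethers are chosen because fluoride buffered with acetic acid removes them without the base that opens ring C or the acid that cyclises the prenyl phenols. Ethers needing acid or hydrogen to remove are excluded by the olefins. The forward step must only avoid free fluoride basicity.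

**17 ⇒ 16.** The C2–C3 bond is cut, which removes ring C and the stereocentre together and leaves the α-diazoketone 16 with a plain O1–CH2–aryl ether. The neighbouring cuts are weaker:
- O1–C2 (oxa-Michael closure of a chalcone) is reversible and runs under the conditions that racemise C2.
- C2–C1' (conjugate arylation of a chromone) needs a ring B metal reagent flanked by the prenyl group and an electron-rich, 8-substituted chromone acceptor.
- C4–C4a (acylation of ring A) leaves the 6/8 regiochemistry open.

The forward reaction, a carbenoid C–H insertion catalysed by a chiral dirhodium carboxylate, must pick one of two enantiotopic benzylic hydrogens and must prefer the C–H bond to the lone pairs of O1.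

**16 ⇒ 14 (through 15).** The C3=N2 unit is removed to give methyl ketone 14. The acetyl group arrives free of charge with phloroacetophenone, whereas an acid chloride–diazomethane route would need a hexasubstituted benzoic acid. The forward step activates the methyl ketone as its trifluoroacetyl derivative 15 and transfers the diazo group with loss of the trifluoroacetyl group.

**14 ⇒ 13 + 9.** The O1–CH2 bond is cut, which divides the molecule into ring A phenol 13 and ring B benzylic alcohol 9, of similar size. A Mitsunobu coupling is preferred to a Williamson alkylation because it is neutral (aryl silyl ethers survive) and avoids a labile, electron-rich benzyl bromide. It requires that the 2-OH be the only free phenol of 13.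

**13 ⇒ 12 ⇒ 10 + 11.** The two O–Si bonds and then the C3–prenyl bond are cut. Phloroacetophenone 10 has two equivalent ring positions, so C-prenylation with 11 can give only one mono-prenyl isomer, 12. In 12 the 4-OH is unchelated and the 6-OH has one ortho neighbour, while the 2-OH lies between the prenyl and acetyl groups, so two equivalents of a bulky silyl chloride should leave exactly the hydroxyl needed for O1.

**9 ⇒ 8 ⇒ 7.** The benzylic C–H bond (aldehyde reduction) and the O3'–Si bond are cut. Aldehyde 7 already carries the complete ring B.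

**7 ⇒ 6 ⇒ 5 ⇒ 4 + 2.** The bond from C7 of the chromene (C2' of the flavanone) to the prenyl group is cut by an aromatic Claisen transform back to the 1,1-dimethylallyl ether 6 of the neighbouring oxygen. The [3,3] shift turns the tertiary allyl ether into a normal prenyl group, and C7 is the only ortho carbon bearing hydrogen. Ether 6 comes from the propargyl ether 5 by semi-hydrogenation, so chloride 2 serves a second time.

**4 ⇒ 3 ⇒ 1 + 2.** The pyran ring is opened by a propargyl Claisen transform to ether 3, and the O–C bond is then cut to 3,4-dihydroxybenzaldehyde 1 and chloride 2. The 4-OH of 1 is the more acidic, and its only free ortho position is the one that must carry the vinyl carbon, so both the etherification and the ring fusion are unambiguous.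

## Roads not taken

**Alternative 1: one-pot double Claisen cascade for ring B.**
- Cut: the C2'–prenyl bond and the pyran ring are disconnected together, back to the mixed bis-ether A1 of 3,4-dihydroxybenzaldehyde (1,1-dimethylallyl on the 3-oxygen, 1,1-dimethylpropargyl on the 4-oxygen).
- Key step: heating A1 in N,N-diethylaniline moves the allyl group to C2 and the propargyl group to C5 and closes the pyran, giving aldehyde A2, which is identical with 7.
- Merits: two C–C bonds and a ring form in one flask, and 7 would be reached in three steps from 1 where the chosen route needs five.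
- Weak points: A1 is awkward to make, because semi-hydrogenation cannot distinguish two alkynes, and a palladium-catalysed tert-allylation of monoether 3 must spare a tertiary propargylic aryl ether that zerovalent palladium can also ionise. The two rearrangements need different temperatures, so the ortho-prenyl phenol formed first sits for hours at the higher one. The cascade also says nothing about C2 or ring C, so the stereocentre would still need a separate event.
- Comparison: this road is shorter for ring B by two steps. The chosen plan offers in return two rearrangements each run on a single ether at its own temperature, and a key step spent on the stereocentre, which is the real difficulty. If the cascade proved clean, A2 could replace steps 2 to 5 without touching the rest.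

**Alternative 2: chelation-assisted rhodium hydroacylation to close ring C.**
- Cut: the C3–C4 bond and the C2–H bond, back to salicylaldehyde A3, in which O1 carries a 1-arylvinyl group and the future 5-OH is free.
- Key step: cationic monovalent rhodium ([Rh(cod)2]BF4, a chiral bisphosphine, K3PO4) is held by the ortho phenoxide, adds the aldehyde C–H bond across the enol ether and closes ring C to the bis-MOM flavanone A4.
- Merits: perfect atom economy, no diazo compound, only two protecting groups (the 5-OH is the directing group), and a reaction class that is well established for salicylaldehydes.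
- Weak points: an aryl 1-arylvinyl ether on the hindered O1 is much harder to make than a benzyl ether. The stereocentre arises by hydride delivery to a 1,1-disubstituted enol ether in a six-membered closure, so regiochemistry and face selection must both be right while decarbonylation and olefin isomerisation by the rhodium hydride compete. K3PO4 with a free 5-phenoxide at reaction temperature can open a flavanone and erase C2. Removing the MOM ethers needs acid, which cyclises ortho-prenyl phenols.
- Comparison: this road is better in atom economy, safety and protecting-group count. The chosen plan offers in return a precursor made by a Mitsunobu coupling and a diazo transfer, a base-free ring closure and a fluoride deprotection.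

**Alternative 3: ring A grown last on a chiral bromodihydropyranone.**
- Cut: C8–C8a and C4a–C5, so that ring A disappears, back to the (S)-bromodihydropyranone A5 and the bis(trimethylsilyl) dienol ether A6 of a γ-prenylated acetoacetate.
- Key step: with ZnCl2 the γ-carbon of A6 adds to the enol ether carbon of A5, the α-carbon closes onto the ester carbon, and loss of HBr and methanol aromatises ring A to the mono-silyl flavanone A7.
- Merits: ring A needs no protecting groups, the 8-prenyl position is written into the diene, and C2 could be set early on a small heterocycle by an asymmetric hetero-Diels–Alder reaction of aldehyde 8, one of the most reliable enantioselective reactions available.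
- Weak points: the diene must act as nucleophile at its γ-carbon and as electrophile at its ester carbon, whereas such dienes normally keep the ester and give salicylates. The acceptor carbon is the β-carbon of a vinylogous ester and must take a secondary, prenyl-bearing nucleophile. ZnCl2 and the HBr set free act on a C2 that is the benzylic ether of a para-oxygenated arene, so ionisation or β-elimination of O1 can racemise or destroy it. The same acid threatens the prenyl groups and the chromene.
- Comparison: this road is better in protecting-group economy and in the reliability of its enantioselective step. The chosen plan offers in return a ring closure of a known class that forms one bond under neutral conditions, and a stereocentre created in the penultimate step, which then meets only one more reagent.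

Key step: step 12

Assumption: the sense of induction of Rh2(PTTL)4 in this insertion cannot be derived with confidence; the first runs would settle the choice between its two mirror images.

Step 1
Reactants: 1 3,4-dihydroxybenzaldehyde; 2 3-chloro-3-methylbut-1-yne
Product: 3 3-hydroxy-4-[(2-methylbut-3-yn-2-yl)oxy]benzaldehyde
Conditions: 2 (1.3 equiv), K2CO3 (1.1 equiv), KI, CuI (5 mol %), DMF, 60 °C
Reagents that add atoms: none
Why: Copper-assisted O-alkylation of a phenoxide by a tertiary propargylic chloride; one equivalent of weak base ionises only the 4-OH, which is para to the formyl group and the more acidic, so the ether should form there.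

Step 2
Reactants: 3 3-hydroxy-4-[(2-methylbut-3-yn-2-yl)oxy]benzaldehyde
Product: 4 8-hydroxy-2,2-dimethyl-2H-chromene-6-carbaldehyde
Conditions: N,N-diethylaniline, 190 °C
Reagents that add atoms: none
Why: Aryl propargyl ether Claisen rearrangement followed by 1,5-hydrogen shift and 6π-electrocyclisation; the [3,3] shift can end productively only at C5, the single hydrogen-bearing ortho position of the ether oxygen, which fixes the ring fusion.

Step 3
Reactants: 4 8-hydroxy-2,2-dimethyl-2H-chromene-6-carbaldehyde; 2 3-chloro-3-methylbut-1-yne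
Product: 5 2,2-dimethyl-8-[(2-methylbut-3-yn-2-yl)oxy]-2H-chromene-6-carbaldehyde
Conditions: 2 (2 equiv), K2CO3 (2 equiv), KI, CuI (5 mol %), DMF, 65 °C
Reagents that add atoms: none
Why: The same copper-assisted propargylation on the one remaining phenol; the temperature is far below that of a propargyl Claisen rearrangement, so the ether should persist.

Step 4
Reactants: 5 2,2-dimethyl-8-[(2-methylbut-3-yn-2-yl)oxy]-2H-chromene-6-carbaldehyde
Product: 6 2,2-dimethyl-8-[(2-methylbut-3-en-2-yl)oxy]-2H-chromene-6-carbaldehyde
Conditions: H2 (1 atm), Pd/CaCO3 poisoned with Pb(OAc)2 (Lindlar catalyst), quinoline, EtOAc, rt, stopped after one equivalent of H2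
Reagents that add atoms: none
Why: Lindlar semi-hydrogenation; the terminal alkyne binds the poisoned palladium far better than the disubstituted chromene olefin or the aldehyde, so the reduction should stop at the vinyl ether.

Step 5
Reactants: 6 2,2-dimethyl-8-[(2-methylbut-3-en-2-yl)oxy]-2H-chromene-6-carbaldehyde
Product: 7 8-hydroxy-2,2-dimethyl-7-(3-methylbut-2-en-1-yl)-2H-chromene-6-carbaldehyde
Conditions: N,N-diethylaniline, 140 °C
Reagents that add atoms: none
Why: Aromatic Claisen rearrangement of a 1,1-dimethylallyl aryl ether; the [3,3] shift inverts the allyl unit so the ring receives a normal prenyl group, and C7 is the only ortho carbon whose dienone can enolise, so the prenyl group should end between the hydroxyl and the formyl group.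

Step 6
Reactants: 7 8-hydroxy-2,2-dimethyl-7-(3-methylbut-2-en-1-yl)-2H-chromene-6-carbaldehyde
Product: 8 2,2-dimethyl-7-(3-methylbut-2-en-1-yl)-8-(triisopropylsilyloxy)-2H-chromene-6-carbaldehyde
Conditions: iPr3SiOTf, 2,6-lutidine, CH2Cl2, 0 °C
Reagents that add atoms: triisopropylsilyl trifluoromethanesulfonate, CC(C)[Si](OS(=O)(=O)C(F)(F)F)(C(C)C)C(C)C
Why: Silylation of a hindered phenol with a silyl triflate and a non-nucleophilic base; the triisopropylsilyl ether should survive hydride, Mitsunobu conditions, amide base and the rhodium carbenoid and later leave with fluoride.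

Step 7
Reactants: 8 2,2-dimethyl-7-(3-methylbut-2-en-1-yl)-8-(triisopropylsilyloxy)-2H-chromene-6-carbaldehyde
Product: 9 [2,2-dimethyl-7-(3-methylbut-2-en-1-yl)-8-(triisopropylsilyloxy)-2H-chromen-6-yl]methanol
Conditions: NaBH4, MeOH/THF, 0 °C
Reagents that add atoms: none
Why: Borohydride reduction of an aryl aldehyde; the olefins and the aryl silyl ether are inert to it at 0 °C.

Step 8
Reactants: 10 2,4,6-trihydroxyacetophenone; 11 prenyl bromide
Product: 12 1-[2,4,6-trihydroxy-3-(3-methylbut-2-en-1-yl)phenyl]ethanone
Conditions: 11 (1.0 equiv), DBU (1.0 equiv), THF, 0 °C to rt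
Reagents that add atoms: none
Why: C-alkylation of a phloroglucinol-type phenoxide, which reacts at carbon like an enolate; the two ring positions of 10 are equivalent, so mono-prenylation can give only one isomer, and O-prenyl and bis-prenyl by-products are removed by chromatography.

Step 9
Reactants: 12 1-[2,4,6-trihydroxy-3-(3-methylbut-2-en-1-yl)phenyl]ethanone
Product: 13 1-[2-hydroxy-3-(3-methylbut-2-en-1-yl)-4,6-bis(triisopropylsilyloxy)phenyl]ethanone
Conditions: iPr3SiCl (2.2 equiv), imidazole, DMF, 0 °C to rt
Reagents that add atoms: triisopropylsilyl chloride, CC(C)[Si](Cl)(C(C)C)C(C)C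
Why: Regioselective phenol silylation; the unchelated 4-OH should react first, then the 6-OH with a single ortho neighbour, while the 2-OH between the prenyl and acetyl groups keeps the hydrogen bond to the carbonyl and is too crowded for a third triisopropylsilyl group.

Step 10
Reactants: 13 1-[2-hydroxy-3-(3-methylbut-2-en-1-yl)-4,6-bis(triisopropylsilyloxy)phenyl]ethanone; 9 [2,2-dimethyl-7-(3-methylbut-2-en-1-yl)-8-(triisopropylsilyloxy)-2H-chromen-6-yl]methanol
Product: 14 1-[2-{[2,2-dimethyl-7-(3-methylbut-2-en-1-yl)-8-(triisopropylsilyloxy)-2H-chromen-6-yl]methoxy}-3-(3-methylbut-2-en-1-yl)-4,6-bis(triisopropylsilyloxy)phenyl]ethanone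
Conditions: PPh3, DIAD, toluene, 0 °C to rt
Reagents that add atoms: none
Why: Mitsunobu etherification of an acidic ortho-acyl phenol with a primary benzylic alcohol; the conditions are neutral, so the three aryl silyl ethers should stay in place, and the small phenoxide oxygen can still reach the activated benzylic carbon.

Step 11
Reactants: 14 1-[2-{[2,2-dimethyl-7-(3-methylbut-2-en-1-yl)-8-(triisopropylsilyloxy)-2H-chromen-6-yl]methoxy}-3-(3-methylbut-2-en-1-yl)-4,6-bis(triisopropylsilyloxy)phenyl]ethanone
Product: 16 2-diazo-1-[2-{[2,2-dimethyl-7-(3-methylbut-2-en-1-yl)-8-(triisopropylsilyloxy)-2H-chromen-6-yl]methoxy}-3-(3-methylbut-2-en-1-yl)-4,6-bis(triisopropylsilyloxy)phenyl]ethanone, via trifluoroacetyl ketone 15 (not isolated)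
Conditions: LiN(SiMe3)2, THF, −78 °C; CF3CO2CH2CF3, −78 °C; dilute aq. HCl wash; crude 15, 4-acetamidobenzenesulfonyl azide, Et3N, H2O (1 equiv), MeCN/THF, rt
Reagents that add atoms: 4-acetamidobenzenesulfonyl azide, CC(=O)Nc1ccc(cc1)S(=O)(=O)N=[N+]=[N-] (the two diazo nitrogens of 16); 2,2,2-trifluoroethyl trifluoroacetate, O=C(OCC(F)(F)F)C(F)(F)F (the trifluoroacetyl group of 15 only)
Why: Detrifluoroacetylative diazo transfer; the kinetic lithium enolate of the methyl ketone is acylated to the 1,3-diketone 15, whose acidic central carbon takes the diazo group from the sulfonyl azide and then loses the trifluoroacetyl group as the N-sulfonyl amide. The methyl group is the only acidic site of 14.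

Step 12
Reactants: 16 2-diazo-1-[2-{[2,2-dimethyl-7-(3-methylbut-2-en-1-yl)-8-(triisopropylsilyloxy)-2H-chromen-6-yl]methoxy}-3-(3-methylbut-2-en-1-yl)-4,6-bis(triisopropylsilyloxy)phenyl]ethanone
Product: 17 (2S)-2-[2,2-dimethyl-7-(3-methylbut-2-en-1-yl)-8-(triisopropylsilyloxy)-2H-chromen-6-yl]-8-(3-methylbut-2-en-1-yl)-5,7-bis(triisopropylsilyloxy)-2,3-dihydro-4H-chromen-4-one
Conditions: Rh2(PTTL)4 (PTTL = N-phthaloyl-tert-leucinate; 2 mol %; whichever enantiomer gives 2S), toluene, 0 °C, 16 added slowly
Reagents that add atoms: none
Why: Rh2(PTTL)4, a tetracarboxylate of divalent rhodium, takes nitrogen from 16 and gives an electrophilic rhodium carbenoid at C3. The carbenoid inserts into one benzylic C–H bond of the O1–CH2 group through a three-centre, hydride-transfer-like transition state, so that the C2–C3 bond forms and the hydrogen ends on C3. The closest known reaction type is the chiral dirhodium carboxylate-catalysed intramolecular C–H insertion of 2-alkoxyaryl α-diazoketones into the ether α-C–H bond, which gives 2-substituted chroman-4-ones. Ring C closes as a 1,6-insertion through the six-membered array C3, C4, C4a, C8a, O1, C2; the usual five-membered mode is closed because the fifth atom is O1, which has no hydrogen. C2 is the only new stereocentre and is set by the catalyst alone, whose phthalimido-walled pocket decides which of the two enantiotopic benzylic hydrogens meets the carbenoid; the 2S sense is required. The step needs C–H insertion to win over oxonium ylide formation at O1 with 1,2-benzyl shift, over attack on the other ortho oxygen, and over addition to the olefins or to ring B. The substrate helps because the positive charge building at C2 is stabilised by O1 and by the para pyran oxygen of ring B, because O1 is a weak donor (conjugated to an acyl-bearing ring and flanked by the prenyl group), because the two ortho substituents twist the diazoketone out of the ring plane, which a planar five-membered ylide tolerates badly, and because the bulky silyl group shields the 6-oxygen. The prenyl and chromene olefins can be reached only through rings of seven or more atoms, and slow addition keeps carbene dimerisation down.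

Step 13
Reactants: 17 (2S)-2-[2,2-dimethyl-7-(3-methylbut-2-en-1-yl)-8-(triisopropylsilyloxy)-2H-chromen-6-yl]-8-(3-methylbut-2-en-1-yl)-5,7-bis(triisopropylsilyloxy)-2,3-dihydro-4H-chromen-4-one
Product: 18 (2S)-5,7-dihydroxy-2-[8-hydroxy-2,2-dimethyl-7-(3-methylbut-2-en-1-yl)-2H-chromen-6-yl]-8-(3-methylbut-2-en-1-yl)-2,3-dihydro-4H-chromen-4-one
Conditions: Bu4NF (3.5 equiv), AcOH (3.5 equiv), THF, 0 °C
Reagents that add atoms: none
Why: Fluoride cleavage of aryl silyl ethers; acetic acid keeps the medium near neutral, so ring C should not open to the chalcone and C2 should keep its configuration, and no acid strong enough to cyclise the prenyl phenols is present.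

## Compound list

1 | 3,4-dihydroxybenzaldehyde | O=Cc1ccc(O)c(O)c1 | starting material
2 | 3-chloro-3-methylbut-1-yne | CC(C)(Cl)C#C | starting material
3 | 3-hydroxy-4-[(2-methylbut-3-yn-2-yl)oxy]benzaldehyde | O=Cc1ccc(OC(C)(C)C#C)c(O)c1 | intermediate
4 | 8-hydroxy-2,2-dimethyl-2H-chromene-6-carbaldehyde | O=Cc1cc(O)c2OC(C)(C)C=Cc2c1 | intermediate
5 | 2,2-dimethyl-8-[(2-methylbut-3-yn-2-yl)oxy]-2H-chromene-6-carbaldehyde | O=Cc1cc(OC(C)(C)C#C)c2OC(C)(C)C=Cc2c1 | intermediate
6 | 2,2-dimethyl-8-[(2-methylbut-3-en-2-yl)oxy]-2H-chromene-6-carbaldehyde | O=Cc1cc(OC(C)(C)C=C)c2OC(C)(C)C=Cc2c1 | intermediate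
7 | 8-hydroxy-2,2-dimethyl-7-(3-methylbut-2-en-1-yl)-2H-chromene-6-carbaldehyde | CC(C)=CCc1c(C=O)cc2C=CC(C)(C)Oc2c1O | intermediate
8 | 2,2-dimethyl-7-(3-methylbut-2-en-1-yl)-8-(triisopropylsilyloxy)-2H-chromene-6-carbaldehyde | CC(C)=CCc1c(C=O)cc2C=CC(C)(C)Oc2c1O[Si](C(C)C)(C(C)C)C(C)C | intermediate
9 | [2,2-dimethyl-7-(3-methylbut-2-en-1-yl)-8-(triisopropylsilyloxy)-2H-chromen-6-yl]methanol | CC(C)=CCc1c(CO)cc2C=CC(C)(C)Oc2c1O[Si](C(C)C)(C(C)C)C(C)C | intermediate
10 | 2,4,6-trihydroxyacetophenone | CC(=O)c1c(O)cc(O)cc1O | starting material
11 | prenyl bromide (1-bromo-3-methylbut-2-ene) | CC(C)=CCBr | starting material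
12 | 1-[2,4,6-trihydroxy-3-(3-methylbut-2-en-1-yl)phenyl]ethanone | CC(=O)c1c(O)cc(O)c(CC=C(C)C)c1O | intermediate
13 | 1-[2-hydroxy-3-(3-methylbut-2-en-1-yl)-4,6-bis(triisopropylsilyloxy)phenyl]ethanone | CC(=O)c1c(O[Si](C(C)C)(C(C)C)C(C)C)cc(O[Si](C(C)C)(C(C)C)C(C)C)c(CC=C(C)C)c1O | intermediate
14 | 1-[2-{[2,2-dimethyl-7-(3-methylbut-2-en-1-yl)-8-(triisopropylsilyloxy)-2H-chromen-6-yl]methoxy}-3-(3-methylbut-2-en-1-yl)-4,6-bis(triisopropylsilyloxy)phenyl]ethanone | CC(=O)c1c(O[Si](C(C)C)(C(C)C)C(C)C)cc(O[Si](C(C)C)(C(C)C)C(C)C)c(CC=C(C)C)c1OCc1cc2C=CC(C)(C)Oc2c(O[Si](C(C)C)(C(C)C)C(C)C)c1CC=C(C)C | intermediate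
15 | 4,4,4-trifluoro-1-[2-{[2,2-dimethyl-7-(3-methylbut-2-en-1-yl)-8-(triisopropylsilyloxy)-2H-chromen-6-yl]methoxy}-3-(3-methylbut-2-en-1-yl)-4,6-bis(triisopropylsilyloxy)phenyl]butane-1,3-dione | O=C(CC(=O)C(F)(F)F)c1c(O[Si](C(C)C)(C(C)C)C(C)C)cc(O[Si](C(C)C)(C(C)C)C(C)C)c(CC=C(C)C)c1OCc1cc2C=CC(C)(C)Oc2c(O[Si](C(C)C)(C(C)C)C(C)C)c1CC=C(C)C | intermediate (not isolated)
16 | 2-diazo-1-[2-{[2,2-dimethyl-7-(3-methylbut-2-en-1-yl)-8-(triisopropylsilyloxy)-2H-chromen-6-yl]methoxy}-3-(3-methylbut-2-en-1-yl)-4,6-bis(triisopropylsilyloxy)phenyl]ethanone | [N-]=[N+]=CC(=O)c1c(O[Si](C(C)C)(C(C)C)C(C)C)cc(O[Si](C(C)C)(C(C)C)C(C)C)c(CC=C(C)C)c1OCc1cc2C=CC(C)(C)Oc2c(O[Si](C(C)C)(C(C)C)C(C)C)c1CC=C(C)C | intermediate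
17 | (2S)-2-[2,2-dimethyl-7-(3-methylbut-2-en-1-yl)-8-(triisopropylsilyloxy)-2H-chromen-6-yl]-8-(3-methylbut-2-en-1-yl)-5,7-bis(triisopropylsilyloxy)-2,3-dihydro-4H-chromen-4-one | CC(C)=CCc1c([C@@H]2CC(=O)c3c(O[Si](C(C)C)(C(C)C)C(C)C)cc(O[Si](C(C)C)(C(C)C)C(C)C)c(CC=C(C)C)c3O2)cc2c(c1O[Si](C(C)C)(C(C)C)C(C)C)OC(C)(C)C=C2 | intermediate
18 | (2S)-5,7-dihydroxy-2-[8-hydroxy-2,2-dimethyl-7-(3-methylbut-2-en-1-yl)-2H-chromen-6-yl]-8-(3-methylbut-2-en-1-yl)-2,3-dihydro-4H-chromen-4-one (CNP0328260.1) | CC(C)=CCc1c([C@@H]2CC(=O)c3c(O)cc(O)c(CC=C(C)C)c3O2)cc2c(c1O)OC(C)(C)C=C2 | target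

## Step count and risks

Total: 13 steps. Longest linear sequence: 11 steps (steps 1 to 7, then 10 to 13). The ring A branch (steps 8 and 9) joins at step 10.

**Step 12 (key step).** Two processes are most likely to go wrong. The carbenoid may be captured by the lone pair of O1, and the resulting oxonium ylide would shift its electron-rich benzyl group to carbon instead of giving C–H insertion. Independently, face selection may be poor, because a terminal diazoketone gives a very reactive carbenoid with an early transition state. The fallback gives up the C2–C3 bond and closes ring C at O1–C2 by a catalytic asymmetric oxa-Michael addition. It sets out from phenol 13 and aldehyde 8 and returns at 17. The dianion of 13 (LiN(SiMe3)2, three equivalents) would be C-acylated with di-tert-butyl dicarbonate to the β-keto ester tert-butyl 3-[2-hydroxy-3-(3-methylbut-2-en-1-yl)-4,6-bis(triisopropylsilyloxy)phenyl]-3-oxopropanoate F1. Knoevenagel condensation of F1 with 8 (piperidinium acetate, toluene, molecular sieves) would give the alkylidene β-keto ester tert-butyl 2-[2-hydroxy-3-(3-methylbut-2-en-1-yl)-4,6-bis(triisopropylsilyloxy)benzoyl]-3-[2,2-dimethyl-7-(3-methylbut-2-en-1-yl)-8-(triisopropylsilyloxy)-2H-chromen-6-yl]prop-2-enoate F2. A cinchona-derived bifunctional thiourea, in the pseudo-enantiomeric form that gives 2S, would then close the ring to the 3-tert-butoxycarbonyl derivative of 17, F3. TsOH in toluene at 80 °C would remove the ester as isobutene and CO2, conditions under which flavanone 3-carboxylates are known to decarboxylate without loss of configuration at C2, giving 17.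

**Step 9 (and the yield of step 8).** The only control over which ortho hydroxyl is silylated is steric, so silylation may occur at the 2-OH or run on to the tris-ether, and step 8 may over-alkylate. The fallback makes the regiochemistry structural. It sets out from 10 and returns at 13. Bis-silylation of 10 (iPr3SiCl, imidazole), whose two ortho hydroxyls are equivalent, would give 1-[2-hydroxy-4,6-bis(triisopropylsilyloxy)phenyl]ethanone F4. O-Allylation of the remaining phenol with tert-butyl 2-methylbut-3-en-2-yl carbonate and Pd(PPh3)4 (zerovalent palladium, attack at the substituted allyl terminus) would give 1-[2-[(2-methylbut-3-en-2-yl)oxy]-4,6-bis(triisopropylsilyloxy)phenyl]ethanone F5. An aromatic Claisen rearrangement (N,N-diethylaniline, 130 °C) can then deliver the prenyl group only to C3, the one hydrogen-bearing ortho carbon, which gives 13.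

**Step 10.** The phenol of 13 is hydrogen-bonded and flanked on both sides, so the coupling may stall. The activated benzylic oxyphosphonium ion may instead ionise and alkylate an electron-rich ring at carbon. The fallback replaces the redox condensation by a Williamson ether synthesis. It sets out from 9 and returns at 14. Alcohol 9 would be converted (CBr4, PPh3, CH2Cl2, 0 °C) into 6-(bromomethyl)-2,2-dimethyl-7-(3-methylbut-2-en-1-yl)-8-(triisopropylsilyloxy)-2H-chromene F6, which is used at once to alkylate 13 (K2CO3, Bu4NI, acetone, rt) to give 14.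

**Step 11.** Acylation of the twisted, doubly ortho-substituted enolate by the trifluoroacetate may be incomplete, and the neighbouring silyl group may migrate from oxygen to the enolate. The fallback avoids the enolate altogether. It sets out from 14 and returns at 16. Heating 14 with N,N-dimethylformamide dimethyl acetal would give the enaminone (E)-3-(dimethylamino)-1-[2-{[2,2-dimethyl-7-(3-methylbut-2-en-1-yl)-8-(triisopropylsilyloxy)-2H-chromen-6-yl]methoxy}-3-(3-methylbut-2-en-1-yl)-4,6-bis(triisopropylsilyloxy)phenyl]prop-2-en-1-one F7. Diazo transfer to the enamine double bond with 4-acetamidobenzenesulfonyl azide (cycloaddition, then loss of the N-sulfonyl formamidine) would give 16.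

## Further compounds

F1 | step 12 | tert-butyl 3-[2-hydroxy-3-(3-methylbut-2-en-1-yl)-4,6-bis(triisopropylsilyloxy)phenyl]-3-oxopropanoate | CC(C)(C)OC(=O)CC(=O)c1c(O[Si](C(C)C)(C(C)C)C(C)C)cc(O[Si](C(C)C)(C(C)C)C(C)C)c(CC=C(C)C)c1O
F2 | step 12 | tert-butyl 2-[2-hydroxy-3-(3-methylbut-2-en-1-yl)-4,6-bis(triisopropylsilyloxy)benzoyl]-3-[2,2-dimethyl-7-(3-methylbut-2-en-1-yl)-8-(triisopropylsilyloxy)-2H-chromen-6-yl]prop-2-enoate (double-bond isomers) | CC(C)(C)OC(=O)C(=Cc1cc2C=CC(C)(C)Oc2c(O[Si](C(C)C)(C(C)C)C(C)C)c1CC=C(C)C)C(=O)c1c(O[Si](C(C)C)(C(C)C)C(C)C)cc(O[Si](C(C)C)(C(C)C)C(C)C)c(CC=C(C)C)c1O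
F3 | step 12 | tert-butyl (2S)-2-[2,2-dimethyl-7-(3-methylbut-2-en-1-yl)-8-(triisopropylsilyloxy)-2H-chromen-6-yl]-8-(3-methylbut-2-en-1-yl)-4-oxo-5,7-bis(triisopropylsilyloxy)-3,4-dihydro-2H-chromene-3-carboxylate (C3 epimers) | CC(C)=CCc1c([C@@H]2C(C(=O)OC(C)(C)C)C(=O)c3c(O[Si](C(C)C)(C(C)C)C(C)C)cc(O[Si](C(C)C)(C(C)C)C(C)C)c(CC=C(C)C)c3O2)cc2c(c1O[Si](C(C)C)(C(C)C)C(C)C)OC(C)(C)C=C2
F4 | step 9 | 1-[2-hydroxy-4,6-bis(triisopropylsilyloxy)phenyl]ethanone | CC(=O)c1c(O)cc(O[Si](C(C)C)(C(C)C)C(C)C)cc1O[Si](C(C)C)(C(C)C)C(C)C
F5 | step 9 | 1-[2-[(2-methylbut-3-en-2-yl)oxy]-4,6-bis(triisopropylsilyloxy)phenyl]ethanone | CC(=O)c1c(OC(C)(C)C=C)cc(O[Si](C(C)C)(C(C)C)C(C)C)cc1O[Si](C(C)C)(C(C)C)C(C)C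
F6 | step 10 | 6-(bromomethyl)-2,2-dimethyl-7-(3-methylbut-2-en-1-yl)-8-(triisopropylsilyloxy)-2H-chromene | CC(C)=CCc1c(CBr)cc2C=CC(C)(C)Oc2c1O[Si](C(C)C)(C(C)C)C(C)C
F7 | step 11 | (E)-3-(dimethylamino)-1-[2-{[2,2-dimethyl-7-(3-methylbut-2-en-1-yl)-8-(triisopropylsilyloxy)-2H-chromen-6-yl]methoxy}-3-(3-methylbut-2-en-1-yl)-4,6-bis(triisopropylsilyloxy)phenyl]prop-2-en-1-one | CN(C)/C=C/C(=O)c1c(O[Si](C(C)C)(C(C)C)C(C)C)cc(O[Si](C(C)C)(C(C)C)C(C)C)c(CC=C(C)C)c1OCc1cc2C=CC(C)(C)Oc2c(O[Si](C(C)C)(C(C)C)C(C)C)c1CC=C(C)C
A1 | alternative 1 | 3-[(2-methylbut-3-en-2-yl)oxy]-4-[(2-methylbut-3-yn-2-yl)oxy]benzaldehyde | O=Cc1ccc(OC(C)(C)C#C)c(OC(C)(C)C=C)c1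
A2 | alternative 1 | 8-hydroxy-2,2-dimethyl-7-(3-methylbut-2-en-1-yl)-2H-chromene-6-carbaldehyde | CC(C)=CCc1c(C=O)cc2C=CC(C)(C)Oc2c1O
A3 | alternative 2 | 6-hydroxy-4-(methoxymethoxy)-3-(3-methylbut-2-en-1-yl)-2-({1-[8-(methoxymethoxy)-2,2-dimethyl-7-(3-methylbut-2-en-1-yl)-2H-chromen-6-yl]ethenyl}oxy)benzaldehyde | O=Cc1c(O)cc(OCOC)c(CC=C(C)C)c1OC(=C)c1cc2C=CC(C)(C)Oc2c(OCOC)c1CC=C(C)C
A4 | alternative 2 | (2S)-5-hydroxy-7-(methoxymethoxy)-2-[8-(methoxymethoxy)-2,2-dimethyl-7-(3-methylbut-2-en-1-yl)-2H-chromen-6-yl]-8-(3-methylbut-2-en-1-yl)-2,3-dihydro-4H-chromen-4-one | CC(C)=CCc1c([C@@H]2CC(=O)c3c(O)cc(OCOC)c(CC=C(C)C)c3O2)cc2c(c1OCOC)OC(C)(C)C=C2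
A5 | alternative 3 | (2S)-5-bromo-2-[2,2-dimethyl-7-(3-methylbut-2-en-1-yl)-8-(triisopropylsilyloxy)-2H-chromen-6-yl]-2,3-dihydro-4H-pyran-4-one | CC(C)=CCc1c([C@@H]2CC(=O)C(Br)=CO2)cc2c(c1O[Si](C(C)C)(C(C)C)C(C)C)OC(C)(C)C=C2
A6 | alternative 3 | 1-methoxy-7-methyl-1,3-bis(trimethylsilyloxy)octa-1,3,6-triene | COC(O[Si](C)(C)C)=CC(O[Si](C)(C)C)=CCC=C(C)C
A7 | alternative 3 | (2S)-5,7-dihydroxy-2-[2,2-dimethyl-7-(3-methylbut-2-en-1-yl)-8-(triisopropylsilyloxy)-2H-chromen-6-yl]-8-(3-methylbut-2-en-1-yl)-2,3-dihydro-4H-chromen-4-one | CC(C)=CCc1c([C@@H]2CC(=O)c3c(O)cc(O)c(CC=C(C)C)c3O2)cc2c(c1O[Si](C(C)C)(C(C)C)C(C)C)OC(C)(C)C=C2
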